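**Retrosynthetic overview**
1. Debenzylation and oxidation of a C3 carbinol lead back to an anti‑3,5‑dioxygenated diarylheptane. Reductive scission of a benzylic C7–O bond leads from there to an all‑cis 2‑aryl‑6‑(2‑arylethyl)oxan‑4‑ol.
2. Key disconnection C6–C7 (made together with C5–O): Prins cyclisation of vanillin acetate with an (R)‑1‑arylhex‑5‑en‑3‑ol.
3. Rings: both benzene rings are bought. The only ring formed is the temporary oxane O–C7–C6–C5–C4–C3, closed in step 4 and opened in step 6.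
4. Enabling feature: the oxygen on C3 and the benzylic carbon C7 are 1,5‑related with carbinol C5 midway, so an O(C3)–C7 tie gives a six‑membered ring whose position 4 is C5. C7 sits on the 4‑oxygenated 3‑methoxyphenyl ring, whose para oxygen allows the C7–O tie to be cut out again.
5. Stereochemistry: a catalytic allylation sets C3 and the chair Prins transition state relays it to C5. The auxiliary centres C7 and C3 are then erased by reduction and oxidation.

Key step: step 4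

Remark: the chain is numbered C1 (CH2 on the 4‑hydroxy‑3,5‑dimethoxyphenyl ring) to C7 (CH2 on the 4‑hydroxy‑3‑methoxyphenyl ring). The stereocentre C5 of the given SMILES is read as R.

**Step 1**
Reactants: 1 4‑allyl‑2,6‑dimethoxyphenol (methoxyeugenol)
Product: 2 5‑allyl‑2‑(benzyloxy)‑1,3‑dimethoxybenzene
Conditions: BnBr, K2CO3, DMF, 60 °C
Reagents that add atoms: benzyl bromide, BrCc1ccccc1
Why: Williamson etherification of the acidic phenol; the benzyl group should survive every later acidic, basic and oxidative step and leave in the final hydrogenolysis.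

**Step 2**
Reactants: 2 5‑allyl‑2‑(benzyloxy)‑1,3‑dimethoxybenzene
Product: 4 3‑[4‑(benzyloxy)‑3,5‑dimethoxyphenyl]propan‑1‑ol, via B‑alkyl‑9‑BBN adduct 3 (not isolated)
Conditions: 9‑BBN, THF, 0 °C → rt; then NaOH, H2O2, 0 °C → rt
Reagents that add atoms: hydrogen peroxide, OO; 9‑BBN, B1C2CCCC1CCC2 (its atoms stay only in 3)
Why: Brown hydroboration–oxidation; the bulky borane places boron on the terminal alkene carbon, so alkaline peroxide should give the primary alcohol while the aryl ethers stay inert.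

**Step 3**
Reactants: 4 3‑[4‑(benzyloxy)‑3,5‑dimethoxyphenyl]propan‑1‑ol; 5 allyl acetate
Product: 7 (R)‑1‑[4‑(benzyloxy)‑3,5‑dimethoxyphenyl]hex‑5‑en‑3‑ol, via transient aldehyde 6 (not isolated)
Conditions: [Ir(cod)Cl]2 (2.5 mol %), (S)‑Cl,MeO‑BIPHEP (5 mol %), 4‑Cl‑3‑NO2‑C6H3CO2H (10 mol %), Cs2CO3 (20 mol %), THF, 100 °C, sealed tube
Reagents that add atoms: none
Why: Krische‑type iridium‑catalysed transfer‑hydrogenative carbonyl allylation; the alcohol is dehydrogenated to 6 and the chiral cyclometallated π‑allyliridium C,O‑benzoate adds allyl through a closed chair transition state to the Si face (the ligand antipode is the one that addresses this face), which sets the (R)‑carbinol at C3.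

**Step 4**
Reactants: 7 (R)‑1‑[4‑(benzyloxy)‑3,5‑dimethoxyphenyl]hex‑5‑en‑3‑ol; 8 4‑formyl‑2‑methoxyphenyl acetate (vanillin acetate)
Product: 10 (2R,4S,6R)‑6‑{2‑[4‑(benzyloxy)‑3,5‑dimethoxyphenyl]ethyl}‑2‑(4‑hydroxy‑3‑methoxyphenyl)oxan‑4‑ol, via oxanyl trifluoroacetate 9 (not isolated)
Conditions: CF3CO2H (excess), CH2Cl2, 0 °C → rt; concentrate; then K2CO3 (cat.), MeOH, rt
Reagents that add atoms: trifluoroacetic acid, OC(=O)C(F)(F)F
Why: Acid condenses 7 with 8 to the (E)‑oxocarbenium ion ArC7H=O(+)–C3, the terminal alkene carbon C6 attacks C7, and the resulting C5 cation is captured by trifluoroacetate; this is a Prins cyclisation, a reaction type established for 2‑aryl‑6‑(2‑arylethyl)oxanes. The single ring O–C7–C6–C5–C4–C3 closes in a 6‑endo‑trig mode through a chair transition state. C7 is controlled by the E geometry of the oxocarbenium ion with the C3 side chain equatorial, which puts the aryl group equatorial and cis to C3 (this centre is erased later). C5 is controlled by equatorial attack on the delocalised oxanyl cation, so the new C5–O bond is cis to both substituents, and (3R) is thereby translated into the 1,3‑anti O/O array that corresponds to (5R) in the target. The step needs retention of enantiopurity against 2‑oxonia‑Cope rearrangement with aldehyde exchange, and chemoselectivity against arene capture of the cation; the acetate on the para oxygen of 8 keeps the benzylic C7–O bond from ionising, and the large excess of trifluoroacetate should outrun the trialkoxyarene. Methanolysis in the same flask then frees the C5 hydroxyl and the phenol.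

**Step 5**
Reactants: 10 (2R,4S,6R)‑6‑{2‑[4‑(benzyloxy)‑3,5‑dimethoxyphenyl]ethyl}‑2‑(4‑hydroxy‑3‑methoxyphenyl)oxan‑4‑ol
Product: 11 (2R,4S,6R)‑4‑(benzyloxy)‑2‑[4‑(benzyloxy)‑3‑methoxyphenyl]‑6‑{2‑[4‑(benzyloxy)‑3,5‑dimethoxyphenyl]ethyl}oxane
Conditions: NaH, BnBr, Bu4NI (cat.), DMF, 0 °C → rt
Reagents that add atoms: benzyl bromide, BrCc1ccccc1
Why: Double Williamson etherification masks the C5 hydroxyl, which keeps it distinct from the ring oxygen on C3, and turns the para oxygen of the C7 aryl ring back into a donor for the next step.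

**Step 6**
Reactants: 11 (2R,4S,6R)‑4‑(benzyloxy)‑2‑[4‑(benzyloxy)‑3‑methoxyphenyl]‑6‑{2‑[4‑(benzyloxy)‑3,5‑dimethoxyphenyl]ethyl}oxane
Product: 12 (3R,5R)‑5‑(benzyloxy)‑7‑[4‑(benzyloxy)‑3‑methoxyphenyl]‑1‑[4‑(benzyloxy)‑3,5‑dimethoxyphenyl]heptan‑3‑ol
Conditions: Et3SiH (excess), CF3CO2H, CH2Cl2, −20 → 0 °C; aq. NaHCO3
Reagents that add atoms: none
Why: Ionic hydrogenation (Kursanov–Parnes type, SN1 ionisation then hydride transfer); only the C7–O bond carries an aryl ring with a para alkoxy donor, so acid opens the ring to a quinone‑methide‑like benzylic cation that the silane quenches irreversibly, which frees the C3 hydroxyl, erases C7 as a stereocentre and leaves C5 and the plain benzyl ethers untouched.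

**Step 7**
Reactants: 12 (3R,5R)‑5‑(benzyloxy)‑7‑[4‑(benzyloxy)‑3‑methoxyphenyl]‑1‑[4‑(benzyloxy)‑3,5‑dimethoxyphenyl]heptan‑3‑ol
Product: 13 (R)‑5‑(benzyloxy)‑7‑[4‑(benzyloxy)‑3‑methoxyphenyl]‑1‑[4‑(benzyloxy)‑3,5‑dimethoxyphenyl]heptan‑3‑one
Conditions: Dess–Martin periodinane, CH2Cl2, 0 °C → rt
Reagents that add atoms: none
Why: Dess–Martin oxidation of the only free hydroxyl under non‑basic conditions should give the C3 ketone without β‑elimination of the C5 benzyloxy group, and the relay stereocentre C3 disappears.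

**Step 8**
Reactants: 13 (R)‑5‑(benzyloxy)‑7‑[4‑(benzyloxy)‑3‑methoxyphenyl]‑1‑[4‑(benzyloxy)‑3,5‑dimethoxyphenyl]heptan‑3‑one
Product: 14 (R)‑5‑hydroxy‑1‑(4‑hydroxy‑3,5‑dimethoxyphenyl)‑7‑(4‑hydroxy‑3‑methoxyphenyl)heptan‑3‑one (target)
Conditions: H2 (1 atm), Pd(OH)2/C, EtOAc–EtOH, rt
Reagents that add atoms: none
Why: Catalytic hydrogenolysis of two aryl benzyl ethers and one alkyl benzyl ether under neutral conditions spares the aliphatic ketone and gives no opening for retro‑aldol cleavage or dehydration, so C5 stays R.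

**Compound list**
1 | 4‑allyl‑2,6‑dimethoxyphenol | C=CCc1cc(OC)c(O)c(OC)c1 | starting material
2 | 5‑allyl‑2‑(benzyloxy)‑1,3‑dimethoxybenzene | C=CCc1cc(OC)c(OCc2ccccc2)c(OC)c1 | intermediate
3 | 9‑{3‑[4‑(benzyloxy)‑3,5‑dimethoxyphenyl]propyl}‑9‑borabicyclo[3.3.1]nonane | COc1cc(CCCB2C3CCCC2CCC3)cc(OC)c1OCc1ccccc1 | intermediate
4 | 3‑[4‑(benzyloxy)‑3,5‑dimethoxyphenyl]propan‑1‑ol | OCCCc1cc(OC)c(OCc2ccccc2)c(OC)c1 | intermediate
5 | allyl acetate | C=CCOC(C)=O | starting material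
6 | 3‑[4‑(benzyloxy)‑3,5‑dimethoxyphenyl]propanal | O=CCCc1cc(OC)c(OCc2ccccc2)c(OC)c1 | intermediate
7 | (R)‑1‑[4‑(benzyloxy)‑3,5‑dimethoxyphenyl]hex‑5‑en‑3‑ol | C=CC[C@H](O)CCc1cc(OC)c(OCc2ccccc2)c(OC)c1 | intermediate
8 | 4‑formyl‑2‑methoxyphenyl acetate | CC(=O)Oc1ccc(C=O)cc1OC | starting material
9 | (2R,4S,6R)‑2‑(4‑acetoxy‑3‑methoxyphenyl)‑6‑{2‑[4‑(benzyloxy)‑3,5‑dimethoxyphenyl]ethyl}oxan‑4‑yl trifluoroacetate | O1[C@@H](c2ccc(OC(C)=O)c(OC)c2)C[C@@H](OC(=O)C(F)(F)F)C[C@H]1CCc1cc(OC)c(OCc2ccccc2)c(OC)c1 | intermediate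
10 | (2R,4S,6R)‑6‑{2‑[4‑(benzyloxy)‑3,5‑dimethoxyphenyl]ethyl}‑2‑(4‑hydroxy‑3‑methoxyphenyl)oxan‑4‑ol | O1[C@@H](c2ccc(O)c(OC)c2)C[C@@H](O)C[C@H]1CCc1cc(OC)c(OCc2ccccc2)c(OC)c1 | intermediate
11 | (2R,4S,6R)‑4‑(benzyloxy)‑2‑[4‑(benzyloxy)‑3‑methoxyphenyl]‑6‑{2‑[4‑(benzyloxy)‑3,5‑dimethoxyphenyl]ethyl}oxane | O1[C@@H](c2ccc(OCc3ccccc3)c(OC)c2)C[C@@H](OCc2ccccc2)C[C@H]1CCc1cc(OC)c(OCc2ccccc2)c(OC)c1 | intermediate
12 | (3R,5R)‑5‑(benzyloxy)‑7‑[4‑(benzyloxy)‑3‑methoxyphenyl]‑1‑[4‑(benzyloxy)‑3,5‑dimethoxyphenyl]heptan‑3‑ol | COc1cc(CC[C@@H](OCc2ccccc2)C[C@H](O)CCc2cc(OC)c(OCc3ccccc3)c(OC)c2)ccc1OCc1ccccc1 | intermediate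
13 | (R)‑5‑(benzyloxy)‑7‑[4‑(benzyloxy)‑3‑methoxyphenyl]‑1‑[4‑(benzyloxy)‑3,5‑dimethoxyphenyl]heptan‑3‑one | COc1cc(CC[C@@H](OCc2ccccc2)CC(=O)CCc2cc(OC)c(OCc3ccccc3)c(OC)c2)ccc1OCc1ccccc1 | intermediate
14 | (R)‑5‑hydroxy‑1‑(4‑hydroxy‑3,5‑dimethoxyphenyl)‑7‑(4‑hydroxy‑3‑methoxyphenyl)heptan‑3‑one | COc1cc(CC[C@@H](O)CC(=O)CCc2cc(OC)c(O)c(OC)c2)ccc1O | target

**Step count and risks**
Total steps: 8. Longest linear sequence: 8 (1 → 14); 5 and 8 are bought.

Step 4. The risks are erosion of enantiopurity through reversible 2‑oxonia‑Cope rearrangement with aldehyde exchange, sluggish cyclisation, and capture of the ring cation by the electron‑rich arene. The fallback makes the same C6–C7 bond by opening a terminal epoxide with a benzylic organocopper species, with the stereocentre taken from the chiral pool.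
- It sets out from 4. Swern oxidation gives 6, now isolated.
- Propane‑1,3‑dithiol and BF3·OEt2 convert 6 into 2‑{2‑[4‑(benzyloxy)‑3,5‑dimethoxyphenyl]ethyl}‑1,3‑dithiane F1.
- n‑BuLi followed by (S)‑epichlorohydrin gives (S)‑2‑{2‑[4‑(benzyloxy)‑3,5‑dimethoxyphenyl]ethyl}‑2‑(oxiran‑2‑ylmethyl)‑1,3‑dithiane F2.
- 4‑(Benzyloxy)‑3‑methoxybenzylmagnesium chloride F3, made from the benzyl chloride and Mg, opens F2 at its terminal carbon under CuI catalysis. This gives (R)‑4‑[4‑(benzyloxy)‑3‑methoxyphenyl]‑1‑(2‑{2‑[4‑(benzyloxy)‑3,5‑dimethoxyphenyl]ethyl}‑1,3‑dithian‑2‑yl)butan‑2‑ol F4.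
- MeI and CaCO3 in aqueous MeCN unmask the ketone to (R)‑7‑[4‑(benzyloxy)‑3‑methoxyphenyl]‑1‑[4‑(benzyloxy)‑3,5‑dimethoxyphenyl]‑5‑hydroxyheptan‑3‑one F5.
- Hydrogenolysis over Pd/C brings the sequence back to the route at 14.

Step 6. The risks are proton loss from the benzylic cation followed by ionisation next to C5 (loss of configuration), acid cleavage of the aryl benzyl ethers, and ring re‑closure outrunning hydride transfer. The fallback opens the ring oxidatively instead of reductively.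
- It sets out from 11. DDQ in CH2Cl2–pH 7 buffer abstracts hydride from C7, and water opens the ring to (3R,5S)‑5‑(benzyloxy)‑7‑[4‑(benzyloxy)‑3‑methoxyphenyl]‑1‑[4‑(benzyloxy)‑3,5‑dimethoxyphenyl]‑3‑hydroxyheptan‑7‑one F6.
- Dess–Martin oxidation gives (S)‑5‑(benzyloxy)‑7‑[4‑(benzyloxy)‑3‑methoxyphenyl]‑1‑[4‑(benzyloxy)‑3,5‑dimethoxyphenyl]heptane‑3,7‑dione F7.
- H2 over Pd/C in EtOH–AcOH removes the benzyl groups and reduces only the aryl ketone down to CH2. The sequence returns to the route at 14.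

Step 3. The risks are poor facial selectivity or stalled dehydrogenation with this aliphatic alcohol. The fallback separates oxidation from C–C bond formation and uses a chiral Lewis acid.
- It sets out from 4. Swern oxidation gives 6, isolated.
- Keck allylation (allyltributylstannane, (S)‑BINOL/Ti(OiPr)4, 4 Å MS, CH2Cl2, −20 °C; Si‑face attack) gives (R)‑tributyl({1‑[4‑(benzyloxy)‑3,5‑dimethoxyphenyl]hex‑5‑en‑3‑yl}oxy)stannane F8.
- Aqueous work‑up hydrolyses F8, and the sequence returns to the route at 7.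

**Further compounds**
F1 | step 4 | 2‑{2‑[4‑(benzyloxy)‑3,5‑dimethoxyphenyl]ethyl}‑1,3‑dithiane | C1CSC(CCc2cc(OC)c(OCc3ccccc3)c(OC)c2)SC1
F2 | step 4 | (S)‑2‑{2‑[4‑(benzyloxy)‑3,5‑dimethoxyphenyl]ethyl}‑2‑(oxiran‑2‑ylmethyl)‑1,3‑dithiane | C1CSC(CCc2cc(OC)c(OCc3ccccc3)c(OC)c2)(C[C@H]2CO2)SC1
F3 | step 4 | 4‑(benzyloxy)‑3‑methoxybenzylmagnesium chloride | COc1cc(C[Mg]Cl)ccc1OCc1ccccc1
F4 | step 4 | (R)‑4‑[4‑(benzyloxy)‑3‑methoxyphenyl]‑1‑(2‑{2‑[4‑(benzyloxy)‑3,5‑dimethoxyphenyl]ethyl}‑1,3‑dithian‑2‑yl)butan‑2‑ol | COc1cc(CC[C@@H](O)CC2(CCc3cc(OC)c(OCc4ccccc4)c(OC)c3)SCCCS2)ccc1OCc1ccccc1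
F5 | step 4 | (R)‑7‑[4‑(benzyloxy)‑3‑methoxyphenyl]‑1‑[4‑(benzyloxy)‑3,5‑dimethoxyphenyl]‑5‑hydroxyheptan‑3‑one | COc1cc(CC[C@@H](O)CC(=O)CCc2cc(OC)c(OCc3ccccc3)c(OC)c2)ccc1OCc1ccccc1
F6 | step 6 | (3R,5S)‑5‑(benzyloxy)‑7‑[4‑(benzyloxy)‑3‑methoxyphenyl]‑1‑[4‑(benzyloxy)‑3,5‑dimethoxyphenyl]‑3‑hydroxyheptan‑7‑one | COc1cc(C(=O)C[C@@H](OCc2ccccc2)C[C@H](O)CCc2cc(OC)c(OCc3ccccc3)c(OC)c2)ccc1OCc1ccccc1
F7 | step 6 | (S)‑5‑(benzyloxy)‑7‑[4‑(benzyloxy)‑3‑methoxyphenyl]‑1‑[4‑(benzyloxy)‑3,5‑dimethoxyphenyl]heptane‑3,7‑dione | COc1cc(C(=O)C[C@@H](OCc2ccccc2)CC(=O)CCc2cc(OC)c(OCc3ccccc3)c(OC)c2)ccc1OCc1ccccc1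
F8 | step 3 | (R)‑tributyl({1‑[4‑(benzyloxy)‑3,5‑dimethoxyphenyl]hex‑5‑en‑3‑yl}oxy)stannane | C=CC[C@H](O[Sn](CCCC)(CCCC)CCCC)CCc1cc(OC)c(OCc2ccccc2)c(OC)c1
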